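## Retrosynthetic overview

1. The tetronic acid ring is closed last, by Dieckmann condensation of an α‑propanoyloxy methyl ester; its (5S) centre is carried in from methyl (S)‑glycidate.
2. Key disconnection: the CH(CH3)–CH2 bond at the stereocentre next to the diene. It is made by a nickel‑catalysed, radical, enantioconvergent coupling of a racemic dienylic chloride (western half) with a homoallylzinc bromide (eastern half).
3. Western half: the lactam ring is made first (furan as a masked malealdehyde plus (S)‑2‑methylbutylamine), then C3‑alkylation with 5‑iodopent‑1‑yne, carboalumination/crotonaldehyde addition, and chlorination.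
4. Eastern half: 2,3‑dihydrofuran, a methyl cuprate and the glycidate are joined in one 1,2‑metallate rearrangement/epoxide opening that fixes the (Z)‑alkene; then bromide and propanoate.
5. Ring order: lactam (step 1), then tetronic acid (step 9).

Assumption: the (R,R)‑pybox ligand is taken to give the (S) methyl‑bearing centre in step 8; if a model coupling shows the opposite sense, its (S,S) enantiomer is used under the same conditions.

## Route

Step 1
Reactants: 1 furan; 2 (2S)-2-methylbutan-1-amine
Product: 4 1-[(2S)-2-methylbutyl]-1,5-dihydro-2H-pyrrol-2-one, via 2,5-dimethoxy-2,5-dihydrofuran 3 (not isolated)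
Conditions: Br2 (1.0 equiv), Na2CO3, MeOH, −10 °C; filter, concentrate; then 2, aq. HCl (1 equiv), H2O, rt, 24 h; NaHCO3
Reagents that add atoms: water, O
Why: Clauson-Kaas oxidative methoxylation turns furan into a masked (Z)-but-2-enedial, which on acid hydrolysis condenses with the primary amine and tautomerises through the 2-hydroxypyrrole to the unsaturated lactam, a known entry to N-substituted pyrrol-2(5H)-ones that leaves the amine stereocentre untouched.

Step 2
Reactants: 4 1-[(2S)-2-methylbutyl]-1,5-dihydro-2H-pyrrol-2-one; 5 5-iodopent-1-yne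
Product: 8 1-[(2S)-2-methylbutyl]-3-(pent-4-yn-1-yl)-1,5-dihydro-2H-pyrrol-2-one, via lithium pyrrol-2-olate 6 (not isolated), via 1,3-dihydro lactam isomer 7 (not isolated)
Conditions: LiN(SiMe3)2 (1.0 equiv), THF, −78 °C; 5 (1.2 equiv), DMPU, −78 → −20 °C; then DBU (10 mol%), rt
Reagents that add atoms: none
Why: Deprotonation at C5 gives the pyrrol-2-olate, which as a lithium dienolate is alkylated kinetically at the α-carbon C3 by the primary iodide (the alkyne C–H is too weakly acidic to quench it), and DBU then moves the double bond back into conjugation to give the more stable 3-alkyl-3-pyrrolin-2-one (dienolate α-alkylation followed by isomerisation).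

Step 3
Reactants: 8 1-[(2S)-2-methylbutyl]-3-(pent-4-yn-1-yl)-1,5-dihydro-2H-pyrrol-2-one; 9 (2E)-but-2-enal
Product: 11 3-[(4E,7E)-6-hydroxy-4-methylnona-4,7-dien-1-yl]-1-[(2S)-2-methylbutyl]-1,5-dihydro-2H-pyrrol-2-one, via (E)-alkenyldimethylalane 10 (not isolated)
Conditions: AlMe3 (3 equiv), Cp2ZrCl2 (25 mol%), CH2Cl2, 0 °C → rt; then 9 (4 equiv), −78 → 0 °C; aq. Rochelle salt
Reagents that add atoms: trimethylaluminium, C[Al](C)C
Why: Negishi zirconium-catalysed carboalumination adds Me–Al syn across the terminal alkyne with methyl on the internal carbon, which fixes the (E)-trisubstituted alkene, and the alkenylalane then adds 1,2 to the enal; the carbinol centre forms unselectively, which does not matter because it is erased in steps 4 and 8.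

Step 4
Reactants: 11 3-[(4E,7E)-6-hydroxy-4-methylnona-4,7-dien-1-yl]-1-[(2S)-2-methylbutyl]-1,5-dihydro-2H-pyrrol-2-one
Product: 12 3-[(4E,6E)-8-chloro-4-methylnona-4,6-dien-1-yl]-1-[(2S)-2-methylbutyl]-1,5-dihydro-2H-pyrrol-2-one (both C8 epimers)
Conditions: SOCl2 (1.1 equiv), pyridine (1.2 equiv), Et2O, −20 → 0 °C; cold aq. work-up, used crude
Reagents that add atoms: thionyl chloride, O=S(Cl)Cl
Why: Chlorodehydroxylation of the doubly allylic alcohol (SNi′/SN2 through the chlorosulfite) gives the dienylic chloride as its conjugated, thermodynamically preferred isomer, and neither the position nor the configuration of the C–Cl bond matters because step 8 passes through one delocalised pentadienyl radical.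

Step 5
Reactants: 13 2,3-dihydrofuran; 14 methyl (2S)-oxirane-2-carboxylate
Product: 18 methyl (2S,4Z)-2,7-dihydroxy-4-methylhept-4-enoate, via 5-lithio-2,3-dihydrofuran 15 (not isolated), via dihydrofuranyl dimethylcuprate 16 (not isolated), via (Z)-alkenyl methylcuprate 17 (not isolated)
Conditions: t-BuLi (1.0 equiv), THF, −78 → 0 °C; Me2CuLi (from MeLi, 2 equiv, and CuI), Et2O/Me2S, −78 °C → rt; then 14 (1.0 equiv), −78 → −30 °C; aq. NH4Cl
Reagents that add atoms: methyllithium, [Li]C
Why: In the Kocienski 1,2-metallate rearrangement methyl migrates from copper to the lithiated ring carbon with inversion and ring opening, leaving copper cis to the hydroxyethyl arm, so that retentive cuprate opening of the glycidate at its CH2 terminus gives the (Z)-trisubstituted alkene while the (S) carbinol centre is carried over unchanged from C2 of the glycidate.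

Step 6
Reactants: 18 methyl (2S,4Z)-2,7-dihydroxy-4-methylhept-4-enoate
Product: 19 methyl (2S,4Z)-7-bromo-2-hydroxy-4-methylhept-4-enoate
Conditions: CBr4 (1.1 equiv), PPh3 (1.1 equiv), CH2Cl2, −20 → 0 °C
Reagents that add atoms: tetrabromomethane, BrC(Br)(Br)Br
Why: The Appel reaction is selective for the unhindered primary alcohol over the deactivated, hindered α-hydroxy ester and touches neither the stereocentre nor the alkene.

Step 7
Reactants: 19 methyl (2S,4Z)-7-bromo-2-hydroxy-4-methylhept-4-enoate; 20 propanoyl chloride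
Product: 21 methyl (2S,4Z)-7-bromo-4-methyl-2-(propanoyloxy)hept-4-enoate
Conditions: 20 (1.3 equiv), pyridine (2 equiv), DMAP (5 mol%), CH2Cl2, 0 °C → rt
Reagents that add atoms: none
Why: Pyridine/DMAP-catalysed O-acylation (Einhorn-type) installs the propanoate that later supplies C2, C3 and the 3-methyl group of the tetronic acid, with no bond to the stereocentre broken.

Step 8
Reactants: 21 methyl (2S,4Z)-7-bromo-4-methyl-2-(propanoyloxy)hept-4-enoate; 12 3-[(4E,6E)-8-chloro-4-methylnona-4,6-dien-1-yl]-1-[(2S)-2-methylbutyl]-1,5-dihydro-2H-pyrrol-2-one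
Product: 23 methyl (2S,4Z,8S,9E,11E)-4,8,12-trimethyl-15-{1-[(2S)-2-methylbutyl]-2-oxo-2,5-dihydro-1H-pyrrol-3-yl}-2-(propanoyloxy)pentadeca-4,9,11-trienoate, via homoallylzinc bromide 22 (not isolated)
Conditions: 21 (1.3 equiv), Zn dust, I2 (5 mol%), DMA, 70 °C; then 12 (1.0 equiv), NiCl2·DME (10 mol%), 2,6-bis[(4R)-4-(2-phenylethyl)-4,5-dihydro-1,3-oxazol-2-yl]pyridine (13 mol%), NaCl (4 equiv), DMA/DMF 1:1, −10 °C, 24 h
Reagents that add atoms: none
Why: Proposed new method: zinc inserts into the C–Br bond and the alkylzinc enters a nickel/pybox stereoconvergent Negishi coupling in which chloride abstraction by the alkylnickel species turns both enantiomers (and any allylic isomer) of 12 into the same pentadienyl radical, which is captured by the chiral nickel complex and reductively eliminates at the least hindered, methyl-bearing terminus so that the (E,E)-diene stays conjugated and the ligand sets the (S) centre; the closest known reaction is the nickel/pybox asymmetric Negishi coupling of racemic secondary allylic chlorides with alkylzinc halides, extended here from allylic to dienylic chlorides.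

Step 9
Reactants: 23 methyl (2S,4Z,8S,9E,11E)-4,8,12-trimethyl-15-{1-[(2S)-2-methylbutyl]-2-oxo-2,5-dihydro-1H-pyrrol-3-yl}-2-(propanoyloxy)pentadeca-4,9,11-trienoate
Product: 24 (5S)-4-hydroxy-3-methyl-5-[(2Z,6S,7E,9E)-2,6,10-trimethyl-13-{1-[(2S)-2-methylbutyl]-2-oxo-2,5-dihydro-1H-pyrrol-3-yl}trideca-2,7,9-trien-1-yl]furan-2(5H)-one
Conditions: LiN(SiMe3)2 (3.3 equiv), THF, −78 → −20 °C; 1 M HCl
Reagents that add atoms: none
Why: Dieckmann (intramolecular Claisen) condensation of the kinetically formed propanoate enolate onto the methyl ester closes the tetronic acid ring without breaking the C–O stereocentre, the extra base covering the lactam C5–H, and acidification returns the conjugated lactam and the free 4-hydroxybutenolide.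

## Compound list

1 | furan | c1ccoc1 | starting material
2 | (2S)-2-methylbutan-1-amine | CC[C@H](C)CN | starting material
3 | 2,5-dimethoxy-2,5-dihydrofuran (cis/trans mixture) | COC1C=CC(OC)O1 | intermediate
4 | 1-[(2S)-2-methylbutyl]-1,5-dihydro-2H-pyrrol-2-one | CC[C@H](C)CN1CC=CC1=O | intermediate
5 | 5-iodopent-1-yne | C#CCCCI | starting material
6 | lithium 1-[(2S)-2-methylbutyl]-1H-pyrrol-2-olate | CC[C@H](C)Cn1cccc1[O-].[Li+] | intermediate
7 | 1-[(2S)-2-methylbutyl]-3-(pent-4-yn-1-yl)-1,3-dihydro-2H-pyrrol-2-one (both C3 epimers) | CC[C@H](C)CN1C=CC(CCCC#C)C1=O | intermediate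
8 | 1-[(2S)-2-methylbutyl]-3-(pent-4-yn-1-yl)-1,5-dihydro-2H-pyrrol-2-one | CC[C@H](C)CN1CC=C(CCCC#C)C1=O | intermediate
9 | (2E)-but-2-enal | C/C=C/C=O | starting material
10 | dimethyl{(1E)-2-methyl-5-[1-((2S)-2-methylbutyl)-2-oxo-2,5-dihydro-1H-pyrrol-3-yl]pent-1-en-1-yl}alumane | CC[C@H](C)CN1CC=C(CCC/C(C)=C/[Al](C)C)C1=O | intermediate
11 | 3-[(4E,7E)-6-hydroxy-4-methylnona-4,7-dien-1-yl]-1-[(2S)-2-methylbutyl]-1,5-dihydro-2H-pyrrol-2-one (both C6 epimers) | CC[C@H](C)CN1CC=C(CCC/C(C)=C/C(O)/C=C/C)C1=O | intermediate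
12 | 3-[(4E,6E)-8-chloro-4-methylnona-4,6-dien-1-yl]-1-[(2S)-2-methylbutyl]-1,5-dihydro-2H-pyrrol-2-one (both C8 epimers) | CC[C@H](C)CN1CC=C(CCC/C(C)=C/C=C/C(C)Cl)C1=O | intermediate
13 | 2,3-dihydrofuran | C1CC=CO1 | starting material
14 | methyl (2S)-oxirane-2-carboxylate | COC(=O)[C@@H]1CO1 | starting material
15 | (4,5-dihydrofuran-2-yl)lithium | [Li]C1=CCCO1 | intermediate
16 | dilithium (4,5-dihydrofuran-2-yl)dimethylcuprate | [Li+].[Li+].C[Cu-2](C)C1=CCCO1 | intermediate
17 | dilithium methyl[(2Z)-5-oxidopent-2-en-2-yl]cuprate | [Li+].[Li+].[O-]CC/C=C(/C)[Cu-]C | intermediate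
18 | methyl (2S,4Z)-2,7-dihydroxy-4-methylhept-4-enoate | COC(=O)[C@@H](O)C/C(C)=C\CCO | intermediate
19 | methyl (2S,4Z)-7-bromo-2-hydroxy-4-methylhept-4-enoate | COC(=O)[C@@H](O)C/C(C)=C\CCBr | intermediate
20 | propanoyl chloride | CCC(=O)Cl | starting material
21 | methyl (2S,4Z)-7-bromo-4-methyl-2-(propanoyloxy)hept-4-enoate | COC(=O)[C@@H](OC(=O)CC)C/C(C)=C\CCBr | intermediate
22 | bromo[(3Z,6S)-7-methoxy-4-methyl-7-oxo-6-(propanoyloxy)hept-3-en-1-yl]zinc | COC(=O)[C@@H](OC(=O)CC)C/C(C)=C\CC[Zn]Br | intermediate
23 | methyl (2S,4Z,8S,9E,11E)-4,8,12-trimethyl-15-{1-[(2S)-2-methylbutyl]-2-oxo-2,5-dihydro-1H-pyrrol-3-yl}-2-(propanoyloxy)pentadeca-4,9,11-trienoate | CC[C@H](C)CN1CC=C(CCC/C(C)=C/C=C/[C@@H](C)CC/C=C(/C)C[C@H](OC(=O)CC)C(=O)OC)C1=O | intermediate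
24 | (5S)-4-hydroxy-3-methyl-5-[(2Z,6S,7E,9E)-2,6,10-trimethyl-13-{1-[(2S)-2-methylbutyl]-2-oxo-2,5-dihydro-1H-pyrrol-3-yl}trideca-2,7,9-trien-1-yl]furan-2(5H)-one | CC[C@H](C)CN1CC=C(CCC/C(C)=C/C=C/[C@@H](C)CC/C=C(/C)C[C@@H]2OC(=O)C(C)=C2O)C1=O | target

## Step count and risk

Total: 9 steps. Longest linear sequence: 6 steps (1, 2, 3, 4, 8, 9); the eastern branch (5, 6, 7) joins at step 8.

The three steps most likely to fail:

Step 8. A dienylic chloride is outside the proven scope of the stereoconvergent coupling. The pentadienyl intermediate could couple at the central or the tertiary carbon, the alkene geometry could erode, or 12 could ionise and eliminate in the amide solvent. The fallback sets out from 22 and from 10 and returns at 23, and it keeps the nickel step inside its established substrate class. Zinc reagent 22 is coupled under the same NiCl2·DME/pybox conditions with racemic (2E)-4-chloropent-2-ene, a symmetrical secondary allylic chloride, to give methyl (2S,4Z,8S,9E)-4,8-dimethyl-2-(propanoyloxy)undeca-4,9-dienoate F1. Alkenylalane 10 is intercepted in its flask with vinyl bromide, ZnCl2 and Pd(PPh3)4 in THF to give 3-[(4E)-4-methylhepta-4,6-dien-1-yl]-1-[(2S)-2-methylbutyl]-1,5-dihydro-2H-pyrrol-2-one F2. Cross-metathesis of F1 with F2 (second-generation Hoveyda–Grubbs catalyst, RuCl2(H2IMes)(=CH-C6H4-2-O-i-Pr), CH2Cl2, 40 °C, loss of propene) then builds the (E,E)-diene and gives 23; steps 3 (aldehyde addition) and 4 are then not needed.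

Step 2. The pyrrol-2-olate is ambident and may be alkylated at C5 or twice at C3. The fallback sets out from 4 and returns at 8, and it makes the C3–C bond at an sp2 carbon. Lactam 4 is iodinated at C3 by addition–elimination (I2, pyridine, CH2Cl2) to give 3-iodo-1-[(2S)-2-methylbutyl]-1,5-dihydro-2H-pyrrol-2-one F3. F3 is joined to 5 in a nickel-catalysed reductive cross-electrophile coupling (NiBr2·DME, 4,4′-di-tert-butyl-2,2′-bipyridine, Mn powder, DMA, rt), which tolerates the free alkyne and gives 8 directly.

Step 5. The oxy-cuprate 17 may be too sluggish towards the epoxide or may transfer methyl instead of the alkenyl group. The fallback sets out from 17 and from 14 and returns at 18, and it replaces the cuprate epoxide opening by a radical cross-coupling of two halides. Cuprate 17 is quenched with I2 (retention) to give (3Z)-4-iodopent-3-en-1-ol F4. Glycidate 14 is opened at its CH2 terminus with LiI/AcOH in THF to give methyl (2R)-2-hydroxy-3-iodopropanoate F5, with the spatial arrangement unchanged and only the descriptor altered. Nickel-catalysed reductive coupling of F4 with F5 (NiBr2·DME, 4,4′-di-tert-butyl-2,2′-bipyridine, Mn powder, DMA) gives 18 with the (Z)-alkene and the carbinol centre intact.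

## Further compounds

F1 | step 8 | methyl (2S,4Z,8S,9E)-4,8-dimethyl-2-(propanoyloxy)undeca-4,9-dienoate | COC(=O)[C@@H](OC(=O)CC)C/C(C)=C\CC[C@H](C)/C=C/C
F2 | step 8 | 3-[(4E)-4-methylhepta-4,6-dien-1-yl]-1-[(2S)-2-methylbutyl]-1,5-dihydro-2H-pyrrol-2-one | CC[C@H](C)CN1CC=C(CCC/C(C)=C/C=C)C1=O
F3 | step 2 | 3-iodo-1-[(2S)-2-methylbutyl]-1,5-dihydro-2H-pyrrol-2-one | CC[C@H](C)CN1CC=C(I)C1=O
F4 | step 5 | (3Z)-4-iodopent-3-en-1-ol | OCC/C=C(/C)I
F5 | step 5 | methyl (2R)-2-hydroxy-3-iodopropanoate | COC(=O)[C@@H](O)CI
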